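The 1,4-relationship between the C1 ketone and the C4 hydroxyl, across the C2=C3 bond of the cyclohexenone ring, is read as an opened α-methylbutenolide (C1–C4 plus the C4 oxygen). The six-membered carbocycle is therefore closed by a Dieckmann-type acyl transfer: an imide enolate at C6 attacks the lactone carbonyl C1 and the ring C1–O bond is given up. One operation forms C1–C6, the enone and the free C4 hydroxyl. The precursor is a butenolide carrying the geranylgeranyl chain, assembled by a catalytic asymmetric Mukaiyama–Michael reaction of a silyloxyfuran that sets C4 and C5.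

Key step: step 7

Remark on numbering: ring positions are those of the target (C1 ketone, C2 C–CH3, C3 olefinic CH, C4 CHOH, C5 CH bearing the side chain, C6 CH2; C1′ is the first side-chain carbon) and are used for the same atoms in all precursors.
Assumptions: the target SMILES encodes the cis (4S,5S) isomer; all-E geranylgeraniol and ethyl (E)-3-(tributylstannyl)prop-2-enoate are taken as catalogue compounds.

Step 1
Reactants: 1 geranylgeraniol
Product: 2 geranylgeranyl bromide
Conditions: PBr3 (0.4 equiv), Et2O, −10 to 0 °C; crude bromide used at once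
Reagents that add atoms: phosphorus tribromide, BrP(Br)Br
Why: Standard PBr3 bromination of a primary allylic terpenol through its phosphite ester, which at low temperature should give the primary bromide without allylic transposition or loss of the 2E geometry; no stereocentre is involved.

Step 2
Reactants: 2 geranylgeranyl bromide; 3 ethyl (E)-3-(tributylstannyl)prop-2-enoate
Product: 4 ethyl (2E,5E,9E,13E)-6,10,14,18-tetramethylnonadeca-2,5,9,13,17-pentaenoate
Conditions: Pd2(dba)3 (2.5 mol %), P(2-furyl)3 (10 mol %), THF, 50 °C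
Reagents that add atoms: none
Why: Migita–Kosugi–Stille coupling, in which zerovalent palladium ionises the allylic bromide to a π-allyl complex that takes the alkenyl group from tin at its unsubstituted terminus, so the skipped 2,5-diene should form with retention of both alkene geometries; no stereocentre is formed.

Step 3
Reactants: 4 ethyl pentaenoate
Product: 5 (2E,5E,9E,13E)-6,10,14,18-tetramethylnonadeca-2,5,9,13,17-pentaenoic acid
Conditions: LiOH·H2O (3 equiv), THF/MeOH/H2O, 0 to 23 °C; then 1 M HCl to pH 3 at 0 °C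
Reagents that add atoms: lithium hydroxide, [Li+].[OH-]
Why: Saponification of the ethyl ester; hydroxide is too weak a base to deprotonate the doubly allylic C1′ methylene, so the skipped diene should not move into conjugation.

Step 4
Reactants: 5 pentaenoic acid; 6 oxazolidin-2-one
Product: 8 3-[(2E,5E,9E,13E)-6,10,14,18-tetramethylnonadeca-2,5,9,13,17-pentaenoyl]-1,3-oxazolidin-2-one, via mixed pivalic anhydride 7 (not isolated)
Conditions: t-BuCOCl (1.05 equiv), Et3N (2.5 equiv), THF, −20 °C; then LiCl (1.1 equiv), oxazolidin-2-one, −20 to 23 °C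
Reagents that add atoms: none
Why: N-Acylation of the oxazolidinone through the mixed pivalic anhydride under LiCl/Et3N activation, a mild protocol without strong base that should leave the skipped dienoyl system and all alkene geometries intact; no stereocentre is formed.

Step 5
Reactants: 9 3-methylfuran-2(5H)-one
Product: 10 3-methyl-2-(trimethylsilyloxy)furan
Conditions: Me3SiOTf (1.1 equiv), Et3N (1.3 equiv), Et2O, 0 °C; distilled
Reagents that add atoms: trimethylsilyl trifluoromethanesulfonate, C[Si](C)(C)OS(=O)(=O)C(F)(F)F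
Why: Soft enolisation and O-silylation of the butenolide (Et3N removes the γ-proton of the silyl-activated lactone) gives the aromatic 2-silyloxyfuran, the standard preparation of such dienes.

Step 6
Reactants: 8 enoyl imide; 10 3-methyl-2-(trimethylsilyloxy)furan
Product: 11 3-[(3S,5E,9E,13E)-6,10,14,18-tetramethyl-3-[(2S)-4-methyl-5-oxo-2,5-dihydrofuran-2-yl]nonadeca-5,9,13,17-tetraenoyl]-1,3-oxazolidin-2-one
Conditions: Cu(OTf)2 (10 mol %), (S,S)-t-Bu-box [2,2′-(propane-2,2-diyl)bis((4S)-4-tert-butyl-4,5-dihydro-1,3-oxazole)] (11 mol %), (CF3)2CHOH (1.2 equiv), 4 Å MS, CH2Cl2, −40 °C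
Reagents that add atoms: none
Why: Vinylogous Mukaiyama–Michael addition of a 2-silyloxyfuran to an N-enoyl oxazolidinone held s-cis in the square-planar copper bis(oxazoline) chelate, whose tert-butyl group should block the Re face of Cβ so that the furan γ-carbon (future C4) adds to the Si face and sets C5 as S, while the endo-like approach of the furan over the acyl group (the arrangement of an endo [4+2] transition state, usual for this reaction class) gives the anti adduct and sets C4 as S; silyl transfer to (CF3)2CHOH turns the catalyst over.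

Step 7
Reactants: 11 butenolide imide
Product: 13 3-[(1RS,5S,6S)-5-hydroxy-3-methyl-2-oxo-6-[(2E,6E,10E)-3,7,11,15-tetramethylhexadeca-2,6,10,14-tetraen-1-yl]cyclohex-3-ene-1-carbonyl]-1,3-oxazolidin-2-one, via oxa-bridged titanium alkoxide 12 (not isolated)
Conditions: TiCl4 (1.1 equiv), i-Pr2NEt (1.2 equiv), CH2Cl2, −78 to 0 °C; aq NH4Cl
Reagents that add atoms: none
Why: TiCl4 chelates the two imide carbonyls, i-Pr2NEt removes a C6 proton, and the (Z)-chlorotitanium enolate adds through C6 to the lactone carbonyl C1 to give the 7-oxabicyclo[2.2.1]heptene alkoxide 12, whose C1–O(ring) bond then breaks to release the C1 ketone and the C4 alkoxide. The closest known reaction type is the Dieckmann (intramolecular Claisen) condensation onto a lactone, as in the ring-closing half of the Hauser–Kraus annulation and in TiCl4/amine-mediated Dieckmann cyclisations. The six-membered carbocycle closes in the 6-(enolexo)-exo-trig mode, the attacked C=O lying outside the new ring. No bond to C4 or C5 is broken, so the cis relation of hydroxyl and side chain set in step 6 is carried into the ring, while the new C6 centre is a readily epimerised β-dicarbonyl position that disappears in step 8. The step needs chemoselective enolisation of the imide over removal of the vinylogously acidic C4–H of the butenolide (which would scramble C4 through a 2-oxidofuran and open a retro-Michael path); bidentate chelation, the weak amine base and −78 °C should secure this, and C1 is the only electrophilic carbon that C6 can reach, since attack at C3 would close a four-membered ring. Strain release from 12 and formation of the stable titanium β-keto imide chelate should drive the equilibrium to 13.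

Step 8
Reactants: 13 β-keto imide
Product: 15 (4S,5S)-4-hydroxy-2-methyl-5-[(2E,6E,10E)-3,7,11,15-tetramethylhexadeca-2,6,10,14-tetraen-1-yl]cyclohex-2-en-1-one (target), via β-keto acid 14 (not isolated)
Conditions: Yb(OTf)3 (20 mol %), H2O (10 equiv), MeCN, 50 °C
Reagents that add atoms: none
Why: Lewis-acid-catalysed hydrolysis of the N-acyl oxazolidinone (the β-keto imide binds Yb(OTf)3 as a chelate and water attacks the exocyclic carbonyl) gives β-keto acid 14, which loses CO2 under the same near-neutral conditions, so C6 becomes a methylene while C4 and C5 are not involved and the cis (4S,5S) arrangement is retained.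

Compound list
1 | geranylgeraniol, (2E,6E,10E)-3,7,11,15-tetramethylhexadeca-2,6,10,14-tetraen-1-ol | CC(C)=CCC/C(C)=C/CC/C(C)=C/CC/C(C)=C/CO | starting material
2 | geranylgeranyl bromide, (2E,6E,10E)-1-bromo-3,7,11,15-tetramethylhexadeca-2,6,10,14-tetraene | CC(C)=CCC/C(C)=C/CC/C(C)=C/CC/C(C)=C/CBr | intermediate
3 | ethyl (E)-3-(tributylstannyl)prop-2-enoate | CCCC[Sn](CCCC)(CCCC)/C=C/C(=O)OCC | starting material
4 | ethyl (2E,5E,9E,13E)-6,10,14,18-tetramethylnonadeca-2,5,9,13,17-pentaenoate | CC(C)=CCC/C(C)=C/CC/C(C)=C/CC/C(C)=C/C/C=C/C(=O)OCC | intermediate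
5 | (2E,5E,9E,13E)-6,10,14,18-tetramethylnonadeca-2,5,9,13,17-pentaenoic acid | CC(C)=CCC/C(C)=C/CC/C(C)=C/CC/C(C)=C/C/C=C/C(=O)O | intermediate
6 | oxazolidin-2-one | O=C1NCCO1 | starting material
7 | mixed anhydride of acid 5 and pivalic acid (not isolated) | CC(C)=CCC/C(C)=C/CC/C(C)=C/CC/C(C)=C/C/C=C/C(=O)OC(=O)C(C)(C)C | intermediate
8 | 3-[(2E,5E,9E,13E)-6,10,14,18-tetramethylnonadeca-2,5,9,13,17-pentaenoyl]-1,3-oxazolidin-2-one | CC(C)=CCC/C(C)=C/CC/C(C)=C/CC/C(C)=C/C/C=C/C(=O)N1CCOC1=O | intermediate
9 | 3-methylfuran-2(5H)-one | CC1=CCOC1=O | starting material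
10 | 3-methyl-2-(trimethylsilyloxy)furan | Cc1ccoc1O[Si](C)(C)C | intermediate
11 | 3-[(3S,5E,9E,13E)-6,10,14,18-tetramethyl-3-[(2S)-4-methyl-5-oxo-2,5-dihydrofuran-2-yl]nonadeca-5,9,13,17-tetraenoyl]-1,3-oxazolidin-2-one (C4 and C5 both S) | CC(C)=CCC/C(C)=C/CC/C(C)=C/CC/C(C)=C/C[C@@H](CC(=O)N1CCOC1=O)[C@@H]1OC(=O)C(C)=C1 | intermediate
12 | oxa-bridged tetrahedral intermediate, 1-hydroxy-2-methyl-7-oxabicyclo[2.2.1]hept-2-ene with the geranylgeranyl chain at C5 exo (syn to the oxygen bridge) and the oxazolidinone carbonyl at C6; present in the flask as its trichlorotitanium alkoxide, drawn as the free hemiketal (not isolated) | CC(C)=CCC/C(C)=C/CC/C(C)=C/CC/C(C)=C/C[C@@H]1[C@H]2C=C(C)[C@](O)(O2)C1C(=O)N1CCOC1=O | intermediate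
13 | 3-[(1RS,5S,6S)-5-hydroxy-3-methyl-2-oxo-6-[(2E,6E,10E)-3,7,11,15-tetramethylhexadeca-2,6,10,14-tetraen-1-yl]cyclohex-3-ene-1-carbonyl]-1,3-oxazolidin-2-one (C6 epimers and enol form) | CC(C)=CCC/C(C)=C/CC/C(C)=C/CC/C(C)=C/C[C@H]1C(C(=O)N2CCOC2=O)C(=O)C(C)=C[C@H]1O | intermediate
14 | (1RS,5S,6S)-5-hydroxy-3-methyl-2-oxo-6-[(2E,6E,10E)-3,7,11,15-tetramethylhexadeca-2,6,10,14-tetraen-1-yl]cyclohex-3-ene-1-carboxylic acid (not isolated) | CC(C)=CCC/C(C)=C/CC/C(C)=C/CC/C(C)=C/C[C@H]1C(C(=O)O)C(=O)C(C)=C[C@H]1O | intermediate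
15 | (4S,5S)-4-hydroxy-2-methyl-5-[(2E,6E,10E)-3,7,11,15-tetramethylhexadeca-2,6,10,14-tetraen-1-yl]cyclohex-2-en-1-one | CC(C)=CCC/C(C)=C/CC/C(C)=C/CC/C(C)=C/C[C@H]1CC(=O)C(C)=C[C@H]1O | target

Total step count: 8. Longest linear sequence: 7 (steps 1, 2, 3, 4, 6, 7, 8; step 5 is a one-step side branch).

Steps most likely to fail

1. Step 7 (key step). The base may remove the C4 proton of the butenolide alongside or instead of the imide α-proton, so that C4 loses its configuration through the planar 2-oxidofuran or the C4–C5 bond is cleaved by retro-Michael reaction. The chlorotitanium enolate may also be too weak a nucleophile for the conjugated lactone. The fallback sets out from 11 and comes back at 13. The butenolide double bond is first masked by conjugate addition of thiophenol (PhSH, cat. Et3N, CH2Cl2, 0 °C) to give the saturated 3-(phenylsulfanyl) lactone F1, which has no vinylogous acidity and a more electrophilic carbonyl. F1 is cyclised as its sodium enolate (NaN(SiMe3)2, THF, −78 °C) to the sulfanyl keto imide F2. Oxidation with NaIO4 (MeOH/H2O, 0 °C) gives the sulfoxide F3, and its thermal syn-elimination (toluene, 60 °C) restores the C2=C3 bond and delivers 13.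

2. Step 6. Facial discrimination at Cβ may be insufficient, or the anti preference may erode with the long β-substituent, giving the enantiomer (not separable) or the C4 epimer. Should the sense of induction prove opposite to the model, the (R,R)-ligand is used. The fallback sets out from 5 and comes back at 15, and moves stereocontrol from the catalyst to a covalent auxiliary. Acid 5 is coupled under the conditions of step 4 (through 7) with (R)-4-benzyloxazolidin-2-one to the chiral enoyl imide F4. Chelation-controlled Mukaiyama–Michael addition of 10 (Et2AlCl, CH2Cl2, −78 °C; attack anti to the benzyl group) gives the butenolide imide F5, whose stereoisomers are now diastereomers and are removed by chromatography. The conditions of step 7 convert F5 through the bridged alkoxide F6 into the keto imide F7, and the conditions of step 8 release 15 (through 14) together with the auxiliary.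

3. Step 8. Lewis acid and heat may cause loss of water across C4–C5 followed by tautomerisation to the phenol, or the hydrolysis may stall on the enolised keto imide. The fallback sets out from 13 and comes back at 15. Keto imide 13 is transesterified with allyl alcohol (cat. Yb(OTf)3, 23 °C) to the allyl β-keto ester F8. Tsuji–Trost deallylation (Pd(PPh3)4 cat., morpholine, THF, 23 °C) then frees the carboxylic acid 14, which loses CO2 at room temperature to give 15.

Further compounds
F1 | step 7 | 3-[(3S,5E,9E,13E)-6,10,14,18-tetramethyl-3-[(2S)-4-methyl-5-oxo-3-(phenylsulfanyl)oxolan-2-yl]nonadeca-5,9,13,17-tetraenoyl]-1,3-oxazolidin-2-one (C2/C3 of the target numbering as formed) | CC(C)=CCC/C(C)=C/CC/C(C)=C/CC/C(C)=C/C[C@@H](CC(=O)N1CCOC1=O)[C@@H]1OC(=O)C(C)C1Sc1ccccc1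
F2 | step 7 | 3-[(5S,6S)-5-hydroxy-3-methyl-2-oxo-4-(phenylsulfanyl)-6-[(2E,6E,10E)-3,7,11,15-tetramethylhexadeca-2,6,10,14-tetraen-1-yl]cyclohexane-1-carbonyl]-1,3-oxazolidin-2-one | CC(C)=CCC/C(C)=C/CC/C(C)=C/CC/C(C)=C/C[C@H]1C(C(=O)N2CCOC2=O)C(=O)C(C)C(Sc2ccccc2)[C@H]1O
F3 | step 7 | 3-[(5S,6S)-4-(benzenesulfinyl)-5-hydroxy-3-methyl-2-oxo-6-[(2E,6E,10E)-3,7,11,15-tetramethylhexadeca-2,6,10,14-tetraen-1-yl]cyclohexane-1-carbonyl]-1,3-oxazolidin-2-one | CC(C)=CCC/C(C)=C/CC/C(C)=C/CC/C(C)=C/C[C@H]1C(C(=O)N2CCOC2=O)C(=O)C(C)C(S(=O)c2ccccc2)[C@H]1O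
F4 | step 6 | (4R)-4-benzyl-3-[(2E,5E,9E,13E)-6,10,14,18-tetramethylnonadeca-2,5,9,13,17-pentaenoyl]-1,3-oxazolidin-2-one | CC(C)=CCC/C(C)=C/CC/C(C)=C/CC/C(C)=C/C/C=C/C(=O)N1[C@H](Cc2ccccc2)COC1=O
F5 | step 6 | (4R)-4-benzyl-3-[(3S,5E,9E,13E)-6,10,14,18-tetramethyl-3-[(2S)-4-methyl-5-oxo-2,5-dihydrofuran-2-yl]nonadeca-5,9,13,17-tetraenoyl]-1,3-oxazolidin-2-one | CC(C)=CCC/C(C)=C/CC/C(C)=C/CC/C(C)=C/C[C@@H](CC(=O)N1[C@H](Cc2ccccc2)COC1=O)[C@@H]1OC(=O)C(C)=C1
F6 | step 6 | oxa-bridged tetrahedral intermediate carrying the (4R)-4-benzyl auxiliary, counterpart of 12, drawn as the free hemiketal (not isolated) | CC(C)=CCC/C(C)=C/CC/C(C)=C/CC/C(C)=C/C[C@@H]1[C@H]2C=C(C)[C@](O)(O2)C1C(=O)N1[C@H](Cc2ccccc2)COC1=O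
F7 | step 6 | (4R)-4-benzyl-3-[(1RS,5S,6S)-5-hydroxy-3-methyl-2-oxo-6-[(2E,6E,10E)-3,7,11,15-tetramethylhexadeca-2,6,10,14-tetraen-1-yl]cyclohex-3-ene-1-carbonyl]-1,3-oxazolidin-2-one | CC(C)=CCC/C(C)=C/CC/C(C)=C/CC/C(C)=C/C[C@H]1C(C(=O)N2[C@H](Cc3ccccc3)COC2=O)C(=O)C(C)=C[C@H]1O
F8 | step 8 | prop-2-en-1-yl (1RS,5S,6S)-5-hydroxy-3-methyl-2-oxo-6-[(2E,6E,10E)-3,7,11,15-tetramethylhexadeca-2,6,10,14-tetraen-1-yl]cyclohex-3-ene-1-carboxylate | CC(C)=CCC/C(C)=C/CC/C(C)=C/CC/C(C)=C/C[C@H]1C(C(=O)OCC=C)C(=O)C(C)=C[C@H]1O
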